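**Plan**

- Numbering and enabling feature: ring C1 (quaternary; CH3 and the C7=C8 chlorovinyl group), C2H2, C3 (Br, C9H2Br), C4HCl, C5H2, C6HCl. The C1/C6 pair is a ring CH–heteroatom carbon next to a quaternary carbon bearing methyl and a two-carbon alkenyl branch. This is what a γ,γ-disubstituted allylboron unit leaves behind when its γ-carbon adds to a C6 aldehyde.
- Retrosynthesis: C3–Br/C9–Br go back to the C3=C9 methylidene; C4–Cl to C4–OH and then C4–H (allylic oxidation); C8 with its chlorine to a vinyl group via the C7 aldehyde (Wittig, ozonolysis); C6–Cl to C6–OH. The ring bond C1–C6 is then cut (intramolecular allylboration). The open chain is cut at C7–C8 (Suzuki), C1–CH3 (carboalumination), C2–C1 (alkynylation of an allylic chloride) and C4–C5 (enolate alkylation).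
- Forward: the chain C6–C5–C4–C3(=C9)–C2–C1(CH3)=C7–C8–B is assembled in six steps from 3-chloro-2-(chloromethyl)prop-1-ene. The only ring closes in step 7. The halogens follow in the order C6–Cl, chlorovinyl (methylidene masked as a dibromide meanwhile), C4–Cl, C3/C9 dibromide.
- Stereochemistry: C1 and C6 relative from the chair transition state of the E-allylboronate, absolute from a chiral phosphoric acid. C6–Cl and C4–Cl arise by SN2 inversion of alcohols; the C4 oxygen enters anti to C6–Cl in the SeO2 oxidation. The Z-chloroalkene comes from the Wittig reaction, and C3 from axial opening of the bromonium ion.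

Key step: step 7

Remark 1: locants C1–C9 in the Why lines are those of the numbering above; compound names carry their own IUPAC locants.
Remark 2 (assumption): the facial preference of the phosphoric acid is taken to be the same in the ring closure as in intermolecular allylborations, so the (S) acid is the one required.

**Route**

Step 1
Reactants: 1 3-chloro-2-(chloromethyl)prop-1-ene; 2 tert-butyl acetate
Product: 4 tert-butyl 4-(chloromethyl)pent-4-enoate, via lithium enolate 3 (not isolated)
Conditions: LiN(iPr)2, THF, −78 °C; then 1 (3 equiv), DMPU, −78 to 0 °C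
Reagents that add atoms: none
Why: Ester enolate alkylation (SN2) at one allylic C–Cl bond forms C4–C5; the excess of the symmetrical dichloride suppresses double alkylation and the tert-butyl ester resists self-condensation.

Step 2
Reactants: 4 tert-butyl 4-(chloromethyl)pent-4-enoate; 5 ethynylmagnesium bromide
Product: 6 tert-butyl 4-methylidenehept-6-ynoate
Conditions: 5 (2 equiv), CuI (10 mol%), THF, 0 to 40 °C
Reagents that add atoms: none
Why: Copper-catalysed coupling of an alkynyl Grignard reagent with an allylic chloride forms C2–C1 and gives the skipped enyne; SN2 and SN2' attack give the same product because the allyl unit is symmetrical, and the hindered ester is left alone.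

Step 3
Reactants: 6 tert-butyl 4-methylidenehept-6-ynoate
Product: 7 4-methylidenehept-6-yn-1-ol
Conditions: LiAlH4, Et2O, 0 °C; aqueous NaOH work-up
Reagents that add atoms: none
Why: Hydride reduction of the ester gives the primary alcohol (C6 at the alcohol level); the isolated alkyne and alkene do not react with LiAlH4 under these conditions.

Step 4
Reactants: 7 4-methylidenehept-6-yn-1-ol
Product: 9 (E)-7-iodo-6-methyl-4-methylidenehept-6-en-1-ol, via alkenylalane 8 (not isolated)
Conditions: Me3Al (3 equiv), Cp2ZrCl2 (25 mol%), CH2Cl2, 0 °C to rt; then I2, THF, −30 to 0 °C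
Reagents that add atoms: trimethylaluminium C[Al](C)C; iodine II
Why: Negishi zirconium-catalysed carboalumination adds methyl and aluminium syn across the terminal alkyne with aluminium at the terminus, and iodinolysis with retention gives the E-iodide; the hydroxyl is carried as its aluminium alkoxide and the 1,1-disubstituted alkene does not react.

Step 5
Reactants: 9 (E)-7-iodo-6-methyl-4-methylidenehept-6-en-1-ol; 10 2,2'-methylenebis(4,4,5,5-tetramethyl-1,3,2-dioxaborolane)
Product: 11 (E)-6-methyl-4-methylidene-8-(4,4,5,5-tetramethyl-1,3,2-dioxaborolan-2-yl)oct-6-en-1-ol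
Conditions: 10 (1.5 equiv), Pd(P(t-Bu)3)2 (5 mol%), aq KOH, 1,4-dioxane, rt
Reagents that add atoms: none
Why: Suzuki–Miyaura mono-coupling of the geminal diboron reagent (the second boron speeds transmetalation of the first) with the alkenyl iodide proceeds with retention of alkene geometry and gives the E-γ,γ-disubstituted allyl pinacolboronate directly, the free hydroxyl being tolerated.

Step 6
Reactants: 11 (E)-6-methyl-4-methylidene-8-(4,4,5,5-tetramethyl-1,3,2-dioxaborolan-2-yl)oct-6-en-1-ol
Product: 12 (E)-6-methyl-4-methylidene-8-(4,4,5,5-tetramethyl-1,3,2-dioxaborolan-2-yl)oct-6-enal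
Conditions: Dess–Martin periodinane, NaHCO3, CH2Cl2, 0 °C; cold filtration through silica, used at once
Reagents that add atoms: none
Why: Dess–Martin oxidation is fast and buffered at 0 °C, so the allyl–boron bond survives and the aldehyde appears with no achiral acid present (the reason for oxidising an alcohol here and not hydrolysing an acetal); the uncatalysed ring closure should be slow enough for 12 to be passed cold into step 7.

Step 7
Reactants: 12 (E)-6-methyl-4-methylidene-8-(4,4,5,5-tetramethyl-1,3,2-dioxaborolan-2-yl)oct-6-enal
Product: 14 (1R,2S)-2-ethenyl-2-methyl-4-methylidenecyclohexan-1-ol, via borate ester 13 (not isolated)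
Conditions: (S)-TRIP [(S)-3,3'-bis(2,4,6-triisopropylphenyl)-1,1'-binaphthyl-2,2'-diyl hydrogen phosphate] (10 mol%), 4 Å molecular sieves, toluene, −30 °C; aq NaHCO3 work-up
Reagents that add atoms: none
Why: Proposed new method: the aldehyde oxygen binds boron and the allyl unit is transferred through a closed six-membered chair in which the γ-carbon C1 attacks C6 while the double bond moves to C7=C8, the phosphoric acid activating the boronate by hydrogen bonds to a dioxaborolane oxygen and to the formyl hydrogen; the closest known reactions are the phosphoric-acid-catalysed intermolecular allylboration of aldehydes with allyl pinacolboronates and the thermal ring closure of ω-oxo allylboronates. The carbocycle closes 6-exo-trig at the carbonyl group through a trans-fused chair–chair arrangement with the tether carbons C2 and C5 equatorial on C1 and C6. The relative configuration at C1 and C6 (hydroxyl trans to vinyl, methyl axial) follows from the E geometry of the C1=C7 bond in this chair; the absolute configuration comes from the catalyst, the (S) acid being chosen because the (R) acid directs intermolecular additions to the Re face and the Si face of C6 is needed here. The step needs the catalysed pathway to outrun the racemic background, which the low temperature and the low intrinsic reactivity of a γ,γ-disubstituted pinacol boronate should secure, and the sp2 carbon C3 removes the 1,3-diaxial contact of the axial C1 methyl group in the forming ring. Hydrolysis of borate 13 on work-up releases 14.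

Step 8
Reactants: 14 (1R,2S)-2-ethenyl-2-methyl-4-methylidenecyclohexan-1-ol
Product: 15 (1S,2S)-2-chloro-1-ethenyl-1-methyl-5-methylidenecyclohexane
Conditions: PPh3, CCl4, pyridine, MeCN, 60 °C
Reagents that add atoms: carbon tetrachloride ClC(Cl)(Cl)Cl
Why: Appel reaction, in which chloride displaces the alkoxyphosphonium group with inversion to put C6–Cl cis to vinyl; the SN2 step can run in the chair with the C1 methyl axial, where chloride approaches C6 anti to that methyl with no β-substituent in its path, and the non-ionising medium should hold back elimination and 1,2-shifts.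

Step 9
Reactants: 15 (1S,2S)-2-chloro-1-ethenyl-1-methyl-5-methylidenecyclohexane
Product: 16 (1S,2S)-5-bromo-5-(bromomethyl)-2-chloro-1-ethenyl-1-methylcyclohexane (both epimers at the CBr carbon)
Conditions: Br2 (1.0 equiv), CH2Cl2, −78 °C, dark
Reagents that add atoms: bromine BrBr
Why: Electrophilic bromination should pick the electron-rich 1,1-disubstituted alkene over the hindered monosubstituted vinyl group by a wide margin while the methylidene still carries no allylic halogen; the dibromide only masks this alkene during steps 10 and 11, so the configuration at C3 does not matter here.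

Step 10
Reactants: 16 (1S,2S)-5-bromo-5-(bromomethyl)-2-chloro-1-ethenyl-1-methylcyclohexane
Product: 18 (1S,2S)-5-bromo-5-(bromomethyl)-2-chloro-1-methylcyclohexane-1-carbaldehyde, via ozonide 17 (not isolated)
Conditions: O3, CH2Cl2, −78 °C; then Me2S, −78 °C to rt
Reagents that add atoms: ozone [O-][O+]=O
Why: Ozonolysis with reductive work-up cleaves the only remaining C=C bond and removes C8, leaving an α-quaternary aldehyde that can neither epimerise nor eliminate.

Step 11
Reactants: 18 (1S,2S)-5-bromo-5-(bromomethyl)-2-chloro-1-methylcyclohexane-1-carbaldehyde; 19 (chloromethyl)triphenylphosphonium chloride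
Product: 21 (1S,2S)-5-bromo-5-(bromomethyl)-2-chloro-1-[(Z)-2-chloroethenyl]-1-methylcyclohexane, via phosphorus ylide 20 (not isolated)
Conditions: 19, NaN(SiMe3)2, THF, −78 °C; then 18, −78 to 0 °C
Reagents that add atoms: none
Why: Wittig chloromethylenation, in which the salt-free non-stabilised α-chloro ylide and the bulky α-quaternary aldehyde should favour the cis-oxaphosphetane and hence the Z-chloroalkene; any E isomer would be removed by chromatography, and any debromination by the ylide is harmless because step 12 removes both bromines anyway.

Step 12
Reactants: 21 (1S,2S)-5-bromo-5-(bromomethyl)-2-chloro-1-[(Z)-2-chloroethenyl]-1-methylcyclohexane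
Product: 22 (1S,2S)-2-chloro-1-[(Z)-2-chloroethenyl]-1-methyl-5-methylidenecyclohexane
Conditions: Zn dust, AcOH, Et2O, 0 °C
Reagents that add atoms: none
Why: Zinc-mediated reductive elimination of the vicinal dibromide restores the methylidene group; the secondary chloride and the chloroalkene do not react with zinc under these conditions.

Step 13
Reactants: 22 (1S,2S)-2-chloro-1-[(Z)-2-chloroethenyl]-1-methyl-5-methylidenecyclohexane
Product: 23 (1S,4S,5S)-5-chloro-4-[(Z)-2-chloroethenyl]-4-methyl-2-methylidenecyclohexan-1-ol
Conditions: SeO2 (0.5 equiv), t-BuOOH (3 equiv), CH2Cl2, rt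
Reagents that add atoms: tert-butyl hydroperoxide CC(C)(C)OO (terminal oxidant); selenium dioxide O=[Se]=O (oxygen carrier)
Why: SeO2 allylic hydroxylation (ene reaction, then [2,3]-sigmatropic shift) returns the exocyclic double bond and should place oxygen at C4 rather than at C2, which is shielded by the quaternary C1; the oxygen should arrive trans to C6–Cl, axially in the chair with C6–Cl equatorial, since in the other chair the axial path is blocked by the syn-axial chlorine.

Step 14
Reactants: 23 (1S,4S,5S)-5-chloro-4-[(Z)-2-chloroethenyl]-4-methyl-2-methylidenecyclohexan-1-ol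
Product: 24 (1S,2S,4R)-2,4-dichloro-1-[(Z)-2-chloroethenyl]-1-methyl-5-methylidenecyclohexane
Conditions: PPh3, hexachloroacetone, CH2Cl2, −20 to 0 °C
Reagents that add atoms: hexachloroacetone ClC(Cl)(Cl)C(=O)C(Cl)(Cl)Cl
Why: Appel-type chlorination with hexachloroacetone as chlorine source converts allylic alcohols into the unrearranged chlorides with inversion (SN2 rather than SN2'), so the axial C4 oxygen becomes the equatorial C4 chloride cis to C6–Cl.

Step 15
Reactants: 24 (1S,2S,4R)-2,4-dichloro-1-[(Z)-2-chloroethenyl]-1-methyl-5-methylidenecyclohexane
Product: 25 (1S,2R,4S,5S)-1-bromo-1-(bromomethyl)-2,4-dichloro-5-[(Z)-2-chloroethenyl]-5-methylcyclohexane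
Conditions: Br2 (1.0 equiv), CH2Cl2, −78 °C, dark
Reagents that add atoms: bromine BrBr
Why: Bromine should add only to the methylidene group because the chloroalkene is strongly deactivated; with both ring chlorines equatorial the bromonium ion should form on the open equatorial face and be opened by bromide at tertiary C3 in the axial direction, giving axial C3–Br and equatorial CH2Br as in the target and keeping the larger CH2Br group away from the axial chlorovinyl group.

**Compound list**

1 | 3-chloro-2-(chloromethyl)prop-1-ene | ClCC(=C)CCl | starting material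
2 | tert-butyl acetate | CC(=O)OC(C)(C)C | starting material
3 | lithium enolate of tert-butyl acetate (formed in the flask) | C=C(O[Li])OC(C)(C)C | intermediate
4 | tert-butyl 4-(chloromethyl)pent-4-enoate | ClCC(=C)CCC(=O)OC(C)(C)C | intermediate
5 | ethynylmagnesium bromide | C#C[Mg]Br | starting material
6 | tert-butyl 4-methylidenehept-6-ynoate | C#CCC(=C)CCC(=O)OC(C)(C)C | intermediate
7 | 4-methylidenehept-6-yn-1-ol | C#CCC(=C)CCCO | intermediate
8 | (E)-alkenyl(dimethyl)alane carrying the hydroxyl as its dimethylaluminium alkoxide (formed in the flask) | C[Al](C)OCCCC(=C)C/C(C)=C/[Al](C)C | intermediate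
9 | (E)-7-iodo-6-methyl-4-methylidenehept-6-en-1-ol | OCCCC(=C)C/C(C)=C/I | intermediate
10 | 2,2'-methylenebis(4,4,5,5-tetramethyl-1,3,2-dioxaborolane) | CC1(C)OB(CB2OC(C)(C)C(C)(C)O2)OC1(C)C | starting material
11 | (E)-6-methyl-4-methylidene-8-(4,4,5,5-tetramethyl-1,3,2-dioxaborolan-2-yl)oct-6-en-1-ol | OCCCC(=C)C/C(C)=C/CB1OC(C)(C)C(C)(C)O1 | intermediate
12 | (E)-6-methyl-4-methylidene-8-(4,4,5,5-tetramethyl-1,3,2-dioxaborolan-2-yl)oct-6-enal | O=CCCC(=C)C/C(C)=C/CB1OC(C)(C)C(C)(C)O1 | intermediate
13 | pinacol borate ester of 14 (O–B bond at the C6 oxygen; formed in the flask) | C[C@@]1(C=C)CC(=C)CC[C@H]1OB1OC(C)(C)C(C)(C)O1 | intermediate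
14 | (1R,2S)-2-ethenyl-2-methyl-4-methylidenecyclohexan-1-ol (hydroxyl trans to vinyl) | C[C@@]1(C=C)CC(=C)CC[C@H]1O | intermediate
15 | (1S,2S)-2-chloro-1-ethenyl-1-methyl-5-methylidenecyclohexane (chlorine cis to vinyl) | C[C@@]1(C=C)CC(=C)CC[C@@H]1Cl | intermediate
16 | (1S,2S)-5-bromo-5-(bromomethyl)-2-chloro-1-ethenyl-1-methylcyclohexane (epimers at C5) | C[C@@]1(C=C)CC(Br)(CBr)CC[C@@H]1Cl | intermediate
17 | 1,2,4-trioxolane (ozonide) of 16 (formed in the flask) | C[C@@]1(C2OOCO2)CC(Br)(CBr)CC[C@@H]1Cl | intermediate
18 | (1S,2S)-5-bromo-5-(bromomethyl)-2-chloro-1-methylcyclohexane-1-carbaldehyde (epimers at C5) | C[C@@]1(C=O)CC(Br)(CBr)CC[C@@H]1Cl | intermediate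
19 | (chloromethyl)triphenylphosphonium chloride | ClC[P+](c1ccccc1)(c1ccccc1)c1ccccc1.[Cl-] | starting material
20 | (chloromethylidene)triphenylphosphorane (formed in the flask) | ClC=P(c1ccccc1)(c1ccccc1)c1ccccc1 | intermediate
21 | (1S,2S)-5-bromo-5-(bromomethyl)-2-chloro-1-[(Z)-2-chloroethenyl]-1-methylcyclohexane (epimers at C5) | C[C@@]1(/C=C\Cl)CC(Br)(CBr)CC[C@@H]1Cl | intermediate
22 | (1S,2S)-2-chloro-1-[(Z)-2-chloroethenyl]-1-methyl-5-methylidenecyclohexane | C[C@@]1(/C=C\Cl)CC(=C)CC[C@@H]1Cl | intermediate
23 | (1S,4S,5S)-5-chloro-4-[(Z)-2-chloroethenyl]-4-methyl-2-methylidenecyclohexan-1-ol (hydroxyl trans to the ring chlorine) | C[C@@]1(/C=C\Cl)CC(=C)[C@@H](O)C[C@@H]1Cl | intermediate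
24 | (1S,2S,4R)-2,4-dichloro-1-[(Z)-2-chloroethenyl]-1-methyl-5-methylidenecyclohexane (ring chlorines cis) | C[C@@]1(/C=C\Cl)CC(=C)[C@H](Cl)C[C@@H]1Cl | intermediate
25 | (1S,2R,4S,5S)-1-bromo-1-(bromomethyl)-2,4-dichloro-5-[(Z)-2-chloroethenyl]-5-methylcyclohexane | C[C@@]1(/C=C\Cl)C[C@@](Br)(CBr)[C@H](Cl)C[C@@H]1Cl | target

**Step count**

Total steps: 15. Longest linear sequence: 15 steps (1 and 2 to 25).

**Steps most likely to fail**

Step 7. The uncatalysed ring closure may keep pace with the acid-bound pathway, or the acid may discriminate the two faces of C6 poorly, so that enantiomeric purity is eroded. The fallback uses known chemistry and sets out from 12. Aldehyde 12 is left to cyclise without catalyst (toluene, rt to 40 °C); the thermal intramolecular allylboration through the same trans-fused chair should give, after hydrolytic work-up, racemic trans-configured 2-ethenyl-2-methyl-4-methylidenecyclohexan-1-ol F1. Kinetic resolution by lipase-catalysed acylation (Candida antarctica lipase B, vinyl acetate, tert-butyl methyl ether) should acylate the (1R) carbinol, in line with the empirical preference of lipases for secondary alcohols whose larger substituent (here the quaternary side) has the higher priority. This gives (1R,2S)-2-ethenyl-2-methyl-4-methylidenecyclohexyl acetate F2, which is separated from the unreacted (1S,2R) alcohol and cleaved with K2CO3 in MeOH. The fallback returns to the route at 14.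

Step 8. Chloride displacement at C6, next to the quaternary centre, may be outrun by elimination towards C5 or by a 1,2-shift from C1. The fallback sets out from 14 and separates activation from displacement. Tf2O and pyridine in CH2Cl2 at −40 °C should give (1R,2S)-2-ethenyl-2-methyl-4-methylidenecyclohexyl trifluoromethanesulfonate F3. F3 is treated cold with Bu4NCl in toluene/CH2Cl2 (−40 to 0 °C), where the much better leaving group lets the SN2 step run at a temperature at which elimination is slow. The fallback returns to the route at 15.

Step 11. Poor Z/E control in the chloromethylenation, together with loss of material through attack of the ylide on the tertiary bromide, may leave too little pure Z isomer. The fallback sets out from 15 and avoids C=C cleavage altogether. Z-selective cross-metathesis of the vinyl group with (Z)-1,2-dichloroethene under the molybdenum alkylidene Mo(NC6F5)(CHCMe2Ph)(2,5-Me2C4H2N)(O-2,6-(2,4,6-iPr3C6H2)2C6H3) (benzene, rt) should give the Z-chloroalkene directly; the 1,1-disubstituted methylidene group is a poor metathesis partner. No new compound is passed (F0), steps 9 to 12 fall away, and the fallback returns to the route at 22.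

**Further compounds**

F1 | step 7 | racemic 2-ethenyl-2-methyl-4-methylidenecyclohexan-1-ol, hydroxyl trans to vinyl | C[C@@]1(C=C)CC(=C)CC[C@H]1O.C[C@]1(C=C)CC(=C)CC[C@@H]1O
F2 | step 7 | (1R,2S)-2-ethenyl-2-methyl-4-methylidenecyclohexyl acetate | C[C@@]1(C=C)CC(=C)CC[C@H]1OC(C)=O
F3 | step 8 | (1R,2S)-2-ethenyl-2-methyl-4-methylidenecyclohexyl trifluoromethanesulfonate | C[C@@]1(C=C)CC(=C)CC[C@H]1OS(=O)(=O)C(F)(F)F
F0 | step 11 | none | none
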